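The easy step comes first: read how far the clock of one run must be stretched to fit another.

| flask | substrate | coupling partner | precatalyst | temperature | remark | time |
|---|---|---|---|---|---|---|
| north-west | 0.30 M | 0.90 M | 0.75 mM | 30 °C | run made earlier |  |
| west | 0.30 M | 0.90 M | 3 mM | 52 °C | run made earlier |  |
| delta | 0.30 M | 0.900 M | 1.5 mM | 60 °C |  | 6.0 min |
| theta | 0.30 M | 0.900 M | 1.5 mM | 20 °C |  | 6.0 min |
| gamma | 0.30 M | 0.900 M | 1.5 mM | 40 °C |  | 6.0 min |

| run | time / min | intermediate / % | target / % |
|---|---|---|---|
| north-west | 6.00 | 4.3 | 0.7 |
| north-west | 12.0 | 13.8 | 0.5 |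
| north-west | 20.0 | 21.4 | 3.5 |
| north-west | 25.0 | 24.5 | 2.4 |
| north-west | 40.0 | 31.1 | 5.4 |
| west | 0.500 | 4.0 | 0 |
| west | 1.33 | 13.8 | 0 |
| west | 2.50 | 21.4 | 0.7 |
| west | 4.00 | 30.4 | 4.1 |
| west | 6.00 | 31.9 | 6.4 |
| west | 8.00 | 34.8 | 6.3 |

(standard deviation of a reading: 1 percentage point)



* the flask that comes out highest in amount of intermediate, in percent of the substrate charged, or "all alike" when all lie within 1.5 percentage points (delta / theta / gamma / all alike)
* intermediate at the end, in percent of the substrate charged, delta
* intermediate at the end, in percent of the substrate charged, theta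
* intermediate at the end, in percent of the substrate charged, gamma

The north-west run reads 21.4% of intermediate at 20.0 min, and the west run reads 21.4% at 2.50 min. The west run, hotter and with 4.00 times the precatalyst, therefore reads as 8.00 times faster on this pair of readings. Gamma's precatalyst is the geometric mean of the two loadings and its temperature is nearly the midpoint, so this reckoning gives it the square root of that factor. Its 6.0 min then match 17.0 min of the north-west run, where intermediate lies between 13.8% and 21.4%.

The stretch has a border. From the span 2.50 min to 4.00 min to the last span of the west run, conversion per minute reads as dropping by a factor of 5.90. Substrate falls by a factor of only 1.32 over the same time, so the catalyst is read as failing, and the end state is a budget. By 8.00 min the west run has converted 41.1 substrate per precatalyst charged, its turnover number N. The cooler north-west run reaches 146 by 40.0 min. Delta is hotter than the west run and holds half its precatalyst. At the west N it converts 20.5% of its substrate, and that is taken as its cap. The pick here is therefore gamma, narrowly.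

The forecast read the runs as curves that “nearly superimpose if the time axis is stretched”. It gave 28% for delta, 7.5% for theta and 18% for gamma, with delta highest. Its delta stands above the cap, and there the two reckonings part.

    substrate + free catalyst → free catalyst + intermediate (k = 4.60 M⁻¹ s⁻¹, Ea = 46.0 kJ mol⁻¹)
    coupling partner + free catalyst + intermediate ⇌ free catalyst + target (K = 7.00 M⁻¹, k = 3.27 M⁻² s⁻¹, Ea = 46.0 kJ mol⁻¹, ΔH = 9.00 kJ mol⁻¹)
    precatalyst ⇌ free catalyst (K = 0.650, k = 0.00274 s⁻¹, Ea = 86.0 kJ mol⁻¹, ΔH = −76.0 kJ mol⁻¹)
    free catalyst → spent catalyst (k = 0.0115 s⁻¹, Ea = 94.0 kJ mol⁻¹)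
    (constants at 40 °C)

Gamma comes out highest, at 20.9% against 15.6% for delta and 3.21% for theta. Delta at 6.00 min holds 83.4% of its substrate, with 91.4% of the catalyst charged spent. Delta's N is 33.2, lower than the 41.1 read from the west run. The same flask read at 2.5 min has N = 23.7, a share of 0.577 of the west figure. There 63.6% of the catalyst charged is spent, and intermediate stands at 11.4%.

The numbers in the tables are simulated from invented constants, and the scatter is random.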